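**Strategy**

The flavone is cut at the C2–C1' bond that joins ring B to ring C. In 5,7,8-trimethoxychromone, C2 of ring C carries only hydrogen and is the β-carbon of the C2=C3–C4=O enone. A palladium-catalysed oxidative boron-Heck reaction with 2,3,4,5-tetramethoxyphenylboronic acid arylates this C2–H in one operation, with no halogen on either partner and no ring closure. The chromone is made in two steps from 1,2,3,5-tetramethoxybenzene and the boronic acid in one step from 1,2,3,4-tetramethoxybenzene. The coupling gives the fully methylated flavone, and a chelation-directed cleavage of the 5-methyl ether, peri to C4=O, then releases the target.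

Key step: step 4

Remark: the target has no stereocentre; acetophenones 2 and 3 are numbered with the acetyl group at C1, and the ether cleaved in step 1 is the C2 methoxy group next to the C3 methoxy group, whose oxygen becomes O1 of the chromone.

**Route**

Step 1
Reactants: 1 1,2,3,5-tetramethoxybenzene
Product: 3 2-hydroxy-3,4,6-trimethoxyacetophenone, via tetramethoxyacetophenone 2 (not isolated)
Conditions: AcCl (1.2 equiv), AlCl3 (2.5 equiv), Et2O, 0 °C to reflux; then ice/H2O
Reagents that add atoms: acetyl chloride, CC(=O)Cl
Why: Friedel–Crafts acylation at the only kind of ring C–H (flanked by two methoxy groups and para to a third) gives ketone 2, whose AlCl3 chelate then loses the methyl of the C2 methoxy group, which is squeezed between the acetyl and the C3 methoxy group and is therefore the more Lewis-basic and more strained ortho ether (chelation-assisted ortho-O-demethylation).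

Step 2
Reactants: 3 2-hydroxy-3,4,6-trimethoxyacetophenone; 4 N,N-dimethylformamide dimethyl acetal
Product: 6 5,7,8-trimethoxychromone, via enaminone 5 (not isolated)
Conditions: 4 (2 equiv), toluene, 100 °C; evaporate; conc. HCl, CH2Cl2, 40 °C
Reagents that add atoms: none
Why: Condensation of the acetyl methyl group with the amide acetal gives the vinylogous amide 5, and acid then drives conjugate addition of the phenol to its β-carbon with loss of dimethylamine (addition–elimination closure of the pyranone), the standard enaminone route to 2,3-unsubstituted chromones.

Step 3
Reactants: 7 1,2,3,4-tetramethoxybenzene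
Product: 10 2,3,4,5-tetramethoxyphenylboronic acid, via aryllithium 8 (not isolated), via lithium aryltriisopropoxyborate 9 (not isolated)
Conditions: n-BuLi (1.2 equiv), TMEDA (1.2 equiv), THF, 0 °C; B(OiPr)3 (1.5 equiv), −78 °C to rt; 1 M HCl, 0 °C
Reagents that add atoms: triisopropyl borate, CC(C)OB(OC(C)C)OC(C)C; water, O
Why: Directed ortho-metalation, in which a terminal methoxy group guides n-BuLi/TMEDA to the adjacent ring C–H (the two ring hydrogens are equivalent), followed by trapping of the aryllithium with the borate ester and hydrolysis of the ate complex to the boronic acid.

Step 4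
Reactants: 6 5,7,8-trimethoxychromone; 10 2,3,4,5-tetramethoxyphenylboronic acid
Product: 11 5,7,8,2',3',4',5'-heptamethoxyflavone
Conditions: Pd(OCOCF3)2 (10 mol%), 1,10-phenanthroline (20 mol%), O2 (1 atm), DMSO, 90 °C; 10 (2.5 equiv) added in portions
Reagents that add atoms: none
Why: Transmetalation of 10 to the phenanthroline-bound divalent palladium trifluoroacetate gives an aryl–palladium species that adds syn across C2=C3 of 6, with the aryl group going to the electrophilic β-carbon C2 and palladium to C3. Because H-2 is then anti to palladium, the C3-bound metal first epimerises through the oxygen-bound enolate; syn β-hydride elimination then gives the flavone and zerovalent palladium, which O2 returns to the divalent state, and any flavanone formed by protonation of the enolate should be dehydrogenated by the same Pd/DMSO/O2 system. The closest known reaction type is the palladium-catalysed oxidative Heck arylation of chromones with arylboronic acids to give flavones. No ring is closed and no stereocentre is created. The step needs C2 over C3 selectivity, which the enone polarity secures because a preformed aryl–palladium nucleophile is delivered to the β-carbon, whereas direct palladation of the chromone would favour C3. The main competitor is protodeboronation of the electron-rich, ortho-methoxylated boronic acid, which the excess of 10 and its portionwise addition are meant to offset.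

Step 5
Reactants: 11 5,7,8,2',3',4',5'-heptamethoxyflavone
Product: 12 5-hydroxy-7,8,2',3',4',5'-hexamethoxyflavone (target)
Conditions: BCl3 (1 M in CH2Cl2, 1.5 equiv), CH2Cl2, −78 to 0 °C; then H2O/MeOH
Reagents that add atoms: none
Why: Chelation-controlled Lewis-acid demethylation, in which BCl3 bridges the C4 carbonyl and the peri C5 oxygen in a six-membered dichloroboron chelate so that chloride removes only that methyl group, while the other six ethers have no carbonyl partner and should survive at low temperature with near-stoichiometric reagent.

**Compound list**

1 | 1,2,3,5-tetramethoxybenzene | COc1cc(OC)c(OC)c(OC)c1 | starting material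
2 | 2,3,4,6-tetramethoxyacetophenone | CC(=O)c1c(OC)cc(OC)c(OC)c1OC | intermediate (not isolated)
3 | 2-hydroxy-3,4,6-trimethoxyacetophenone | CC(=O)c1c(OC)cc(OC)c(OC)c1O | intermediate
4 | N,N-dimethylformamide dimethyl acetal | COC(OC)N(C)C | starting material
5 | (E)-3-(dimethylamino)-1-(2-hydroxy-3,4,6-trimethoxyphenyl)prop-2-en-1-one | CN(C)/C=C/C(=O)c1c(OC)cc(OC)c(OC)c1O | intermediate (not isolated)
6 | 5,7,8-trimethoxychromone (5,7,8-trimethoxy-4H-chromen-4-one) | COc1cc(OC)c2c(=O)ccoc2c1OC | intermediate
7 | 1,2,3,4-tetramethoxybenzene | COc1ccc(OC)c(OC)c1OC | starting material
8 | (2,3,4,5-tetramethoxyphenyl)lithium | [Li]c1cc(OC)c(OC)c(OC)c1OC | intermediate (not isolated)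
9 | lithium triisopropoxy(2,3,4,5-tetramethoxyphenyl)borate | [Li+].CC(C)O[B-](OC(C)C)(OC(C)C)c1cc(OC)c(OC)c(OC)c1OC | intermediate (not isolated)
10 | 2,3,4,5-tetramethoxyphenylboronic acid | COc1cc(B(O)O)c(OC)c(OC)c1OC | intermediate
11 | 5,7,8,2',3',4',5'-heptamethoxyflavone (5,7,8-trimethoxy-2-(2,3,4,5-tetramethoxyphenyl)-4H-chromen-4-one) | COc1cc(-c2cc(=O)c3c(OC)cc(OC)c(OC)c3o2)c(OC)c(OC)c1OC | intermediate
12 | 5-hydroxy-7,8,2',3',4',5'-hexamethoxyflavone (5-hydroxy-7,8-dimethoxy-2-(2,3,4,5-tetramethoxyphenyl)-4H-chromen-4-one) | COc1cc(-c2cc(=O)c3c(O)cc(OC)c(OC)c3o2)c(OC)c(OC)c1OC | target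

**Step count**

Total: 5 steps. Longest linear sequence: 4 steps (steps 1, 2, 4, 5); the boronic acid branch (step 3) is one step.

**Steps most likely to fail**

1. Step 4. The electron-rich, ortho-substituted boronic acid may lose boron by protodeboronation or homocouple faster than it transmetalates. Insertion into the donor-substituted enone may be slow. The product may also stall at the saturated flavanone oxidation level. The fallback gives up the C–H arylation and builds ring C around the aryl group by known chemistry. It sets out from 7 and 3 and returns at 11. The ortho-lithiation of 7 is repeated as in step 3, and aryllithium 8 is quenched with DMF to give the lithium hemiaminal alkoxide F1, which aqueous HCl converts into 2,3,4,5-tetramethoxybenzaldehyde F2. Claisen–Schmidt condensation of F2 with acetophenone 3 (KOH, EtOH, rt) should give (E)-1-(2-hydroxy-3,4,6-trimethoxyphenyl)-3-(2,3,4,5-tetramethoxyphenyl)prop-2-en-1-one F3. Oxidative cyclisation of this 2'-hydroxychalcone with catalytic I2 in DMSO at 120 °C closes ring C and gives flavone 11.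

2. Step 1. The one-pot acylation and ether cleavage may remove the wrong ortho methyl group, remove both, or stop at the uncleaved ketone, and a mixture of phenols would be carried into the chromone. The fallback separates C-acylation from ether cleavage. It sets out from 1 and returns at 3. Compound 1 is acetylated under Brønsted-acid mixed-anhydride conditions that leave aryl methyl ethers intact (AcOH, (CF3CO)2O, cat. H3PO4, rt), and ketone 2 is isolated and purified. One ortho ether is then cleaved in a separate step with BCl3 (1.05 equiv) in CH2Cl2 at −78 °C. The fixed stoichiometry and low temperature should limit the reaction to a single chelation-directed demethylation at the more crowded C2 methoxy group, giving 3.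

3. Step 3. Deprotonation of the electron-rich arene may be incomplete, and the C–B bond of the product may be lost by protodeboronation during acidic work-up. The fallback fixes the position by electrophilic halogenation and generates the aryllithium by exchange instead of deprotonation. It sets out from 7 and returns at 10. Bromination of 7 (NBS, MeCN, rt) should give 1-bromo-2,3,4,5-tetramethoxybenzene F4. Bromine–lithium exchange (n-BuLi, THF, −78 °C) then forms aryllithium 8 at low temperature. Trapping with B(OiPr)3 gives ate complex 9, and a buffered work-up (aqueous NH4Cl, 0 °C) gives boronic acid 10.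

**Further compounds**

F1 | step 4 | lithium (dimethylamino)(2,3,4,5-tetramethoxyphenyl)methanolate | [Li+].[O-]C(N(C)C)c1cc(OC)c(OC)c(OC)c1OC
F2 | step 4 | 2,3,4,5-tetramethoxybenzaldehyde | COc1cc(C=O)c(OC)c(OC)c1OC
F3 | step 4 | (E)-1-(2-hydroxy-3,4,6-trimethoxyphenyl)-3-(2,3,4,5-tetramethoxyphenyl)prop-2-en-1-one | COc1cc(/C=C/C(=O)c2c(OC)cc(OC)c(OC)c2O)c(OC)c(OC)c1OC
F0 | step 1 | none | none
F4 | step 3 | 1-bromo-2,3,4,5-tetramethoxybenzene | COc1cc(Br)c(OC)c(OC)c1OC
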